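**Plan**
Retrosynthesis: the O–Si bond of a silyl-protected C6 phenol is cut last; before it, the dihydrofuran ring is cut at C2–C3 and O1–C2.
This works because C2 is a single sp3 carbon carrying the trimethoxyphenyl group between O1 and C3, while O1–C7a–C3a–C3 is a phenol oxygen, two arene carbons and a benzylic carbon, i.e. a masked o-quinone methide; C2 can therefore arrive as a benzylidene from a sulfonium ylide.
Further cuts: the benzylic C–S (sulfone) and aryl–allyl bonds in the arene branch; the S–CH2Ar bond and both ring C–S bonds of a chiral thiolane in the sulfonium branch.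
Forward: steps 1–4 build the quinone methide precursor, steps 5–7 the chiral sulfonium salt; step 8 joins them and closes the only new ring (the dihydrofuran); step 9 frees the phenol.
Stereochemistry: C2 comes from the C2-symmetric (2S,5S)-thiolane (ylide face, then inversion on ring closure); C3 from trans-selective C–C bond formation on the (E)-quinone methide; the benzylic centre of the precursor is racemic and is erased.

Key step: step 8

Assumption: the sense of induction of the 2,5-dimethylthiolanium benzylide towards the quinone methide is taken to be the one established for its aldehyde epoxidations (aryl group pointing away from the ring, attack anti to the ring methyl that is cis to the ylidic carbon).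

**Step 1**
Reactants: 1 1-(5-bromo-2,4-dihydroxyphenyl)ethanone
Product: 2 1-(5-allyl-2,4-dihydroxyphenyl)ethanone
Conditions: allylSnBu3, Pd(PPh3)4 (5 mol%), DMF, 90 °C
Reagents that add atoms: allyltributylstannane, C=CC[Sn](CCCC)(CCCC)CCCC
Why: Stille cross-coupling (oxidative addition into the aryl C–Br bond, allyl transfer from tin, reductive elimination) runs under neutral conditions, so the free phenols and the ketone should be tolerated.

**Step 2**
Reactants: 2 1-(5-allyl-2,4-dihydroxyphenyl)ethanone
Product: 3 1-[5-allyl-2-hydroxy-4-(triisopropylsilyloxy)phenyl]ethanone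
Conditions: TIPSCl (1.1 equiv), imidazole, DMF, 0 °C → rt
Reagents that add atoms: triisopropylsilyl chloride, CC(C)[Si](Cl)(C(C)C)C(C)C
Why: Regioselective silyl ether formation: the 2-OH is tied up in a hydrogen bond to the acetyl group and is far less nucleophilic, so the bulky chloride should take only the 4-OH.

**Step 3**
Reactants: 3 1-[5-allyl-2-hydroxy-4-(triisopropylsilyloxy)phenyl]ethanone
Product: 4 racemic 4-allyl-2-(1-hydroxyethyl)-5-(triisopropylsilyloxy)phenol
Conditions: NaBH4, THF/MeOH, 0 °C; used without chromatography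
Reagents that add atoms: none
Why: Borohydride reduction of the aryl ketone should leave the aryl silyl ether and the allyl group alone, and needs no stereocontrol because this centre is erased in step 8.

**Step 4**
Reactants: 4 racemic 4-allyl-2-(1-hydroxyethyl)-5-(triisopropylsilyloxy)phenol
Product: 5 racemic 4-allyl-2-[1-(4-methylbenzenesulfonyl)ethyl]-5-(triisopropylsilyloxy)phenol
Conditions: p-TolSO2H (1.5 equiv), CH2Cl2, rt
Reagents that add atoms: p-toluenesulfinic acid, Cc1ccc(S(=O)O)cc1
Why: Acid-promoted SN1-type benzylic substitution, in which the sulfinic acid ionises the oxygen-stabilised benzylic alcohol and sulfinate is alkylated at sulfur, is the standard entry to 2-(1-sulfonylalkyl)phenols.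

**Step 5**
Reactants: 6 (2R,5R)-hexane-2,5-diol
Product: 7 (2R,5R)-hexane-2,5-diyl dimethanesulfonate
Conditions: MsCl, Et3N, CH2Cl2, −10 °C
Reagents that add atoms: methanesulfonyl chloride, CS(=O)(=O)Cl
Why: Sulfonate ester formation (mesylation) forms only O–S bonds, so both carbinol centres keep their configuration.

**Step 6**
Reactants: 7 (2R,5R)-hexane-2,5-diyl dimethanesulfonate
Product: 8 (2S,5S)-2,5-dimethylthiolane
Conditions: Na2S·9H2O, DMSO, rt; distillation
Reagents that add atoms: sodium sulfide, [Na+].[Na+].[S-2]
Why: Double SN2 displacement by sulfide (intermolecular, then 5-exo-tet) inverts both centres and should turn the (R,R)-dimesylate into the trans (S,S)-thiolane.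

**Step 7**
Reactants: 8 (2S,5S)-2,5-dimethylthiolane; 9 5-(bromomethyl)-1,2,3-trimethoxybenzene (3,4,5-trimethoxybenzyl bromide)
Product: 10 (2S,5S)-2,5-dimethyl-1-[(3,4,5-trimethoxyphenyl)methyl]thiolan-1-ium tetrafluoroborate
Conditions: NaBF4 (aq.), CH2Cl2, rt, 48 h
Reagents that add atoms: sodium tetrafluoroborate, [Na+].F[B-](F)(F)F
Why: S-Alkylation to the sulfonium salt with biphasic anion exchange; the C2 axis makes both sulfur lone pairs equivalent, so a single salt should form, and the non-nucleophilic counter-ion prevents dealkylation.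

**Step 8**
Reactants: 5 racemic 4-allyl-2-[1-(4-methylbenzenesulfonyl)ethyl]-5-(triisopropylsilyloxy)phenol; 10 (2S,5S)-2,5-dimethyl-1-[(3,4,5-trimethoxyphenyl)methyl]thiolan-1-ium tetrafluoroborate
Product: 14 (2S,3S)-5-allyl-3-methyl-6-(triisopropylsilyloxy)-2-(3,4,5-trimethoxyphenyl)-2,3-dihydrobenzofuran, via sulfonium benzylide 11 (not isolated), via ortho-quinone methide 12 (not isolated), via phenoxide sulfonium betaine 13 (not isolated)
Conditions: 10 (1.3 equiv), Cs2CO3 (3 equiv), 4 Å MS, MeCN, −20 → 0 °C
Reagents that add atoms: none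
Why: Proposed new method: Cs2CO3 deprotonates the phenol of 5, which expels p-toluenesulfinate to give quinone methide 12 (both enantiomers of 5 converge), and deprotonates 10 to benzylide 11; carbon attack of 11 on the exocyclic carbon of 12 forms C2–C3 with rearomatisation to betaine 13, whose phenoxide displaces the thiolane at the benzylic carbon with inversion to form O1–C2, a 5-exo-tet closure of the dihydrofuran ring. The closest known reaction types are the formal [4+1] annulation of o-quinone methides released from 2-(1-sulfonylalkyl)phenols with acyl-stabilised sulfonium ylides and the conjugate addition/ring closure of chiral sulfonium benzylides on enones; the extension to a semistabilised benzylide is plausible because its 1,4-addition is irreversible, driven by rearomatisation, and leaves a phenoxide five atoms from a very good sulfonium leaving group. C2 is controlled by the C2-symmetric thiolane: the aryl group of the ylide lies in the plane bisecting the ring and points away from it, the ring methyl cis to the ylidic carbon shields one face, 12 is met on the other, and the invertive closure then gives 2S. C3 is set in the same C–C bond-forming event, in which the (E)-quinone methide and the ylide approach with methyl and aryl anti (the less hindered anti betaine), so the ring closes trans and C3 is S. The step needs 1,4- rather than carbonyl addition, one ylide face and trans diastereoselection; these rest on the aromatisation energy, the thiolane methyl groups and the E geometry of 12, while the silyl ether keeps the second phenol from opening a p-quinone methide/spirocyclopropane pathway.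

**Step 9**
Reactants: 14 (2S,3S)-5-allyl-3-methyl-6-(triisopropylsilyloxy)-2-(3,4,5-trimethoxyphenyl)-2,3-dihydrobenzofuran
Product: 15 (2S,3S)-5-allyl-3-methyl-2-(3,4,5-trimethoxyphenyl)-2,3-dihydrobenzofuran-6-ol
Conditions: TBAF, AcOH, THF, 0 °C → rt
Reagents that add atoms: none
Why: Fluoride-mediated desilylation of the aryl silyl ether, buffered with acetic acid, should free the phenol without touching the allyl group, the benzylic ether or either stereocentre.

**Compound list**
1 | 1-(5-bromo-2,4-dihydroxyphenyl)ethanone | CC(=O)c1cc(Br)c(O)cc1O | starting material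
2 | 1-(5-allyl-2,4-dihydroxyphenyl)ethanone | CC(=O)c1cc(CC=C)c(O)cc1O | intermediate
3 | 1-[5-allyl-2-hydroxy-4-(triisopropylsilyloxy)phenyl]ethanone | CC(=O)c1cc(CC=C)c(O[Si](C(C)C)(C(C)C)C(C)C)cc1O | intermediate
4 | racemic 4-allyl-2-(1-hydroxyethyl)-5-(triisopropylsilyloxy)phenol | CC(O)c1cc(CC=C)c(O[Si](C(C)C)(C(C)C)C(C)C)cc1O | intermediate
5 | racemic 4-allyl-2-[1-(4-methylbenzenesulfonyl)ethyl]-5-(triisopropylsilyloxy)phenol | C=CCc1cc(C(C)S(=O)(=O)c2ccc(C)cc2)c(O)cc1O[Si](C(C)C)(C(C)C)C(C)C | intermediate
6 | (2R,5R)-hexane-2,5-diol | C[C@@H](O)CC[C@@H](C)O | starting material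
7 | (2R,5R)-hexane-2,5-diyl dimethanesulfonate | C[C@@H](OS(C)(=O)=O)CC[C@@H](C)OS(C)(=O)=O | intermediate
8 | (2S,5S)-2,5-dimethylthiolane | C[C@H]1CC[C@H](C)S1 | intermediate
9 | 5-(bromomethyl)-1,2,3-trimethoxybenzene | COc1cc(CBr)cc(OC)c1OC | starting material
10 | (2S,5S)-2,5-dimethyl-1-[(3,4,5-trimethoxyphenyl)methyl]thiolan-1-ium tetrafluoroborate | COc1cc(C[S+]2[C@@H](C)CC[C@@H]2C)cc(OC)c1OC.F[B-](F)(F)F | intermediate
11 | [(2S,5S)-2,5-dimethylthiolan-1-ium-1-yl](3,4,5-trimethoxyphenyl)methanide (sulfonium benzylide) | COc1cc([CH-][S+]2[C@@H](C)CC[C@@H]2C)cc(OC)c1OC | intermediate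
12 | (E)-4-allyl-6-ethylidene-3-(triisopropylsilyloxy)cyclohexa-2,4-dien-1-one (ortho-quinone methide) | C/C=C1\C=C(CC=C)C(O[Si](C(C)C)(C(C)C)C(C)C)=CC1=O | intermediate
13 | 4-allyl-2-[(1R,2S)-1-[(2S,5S)-2,5-dimethylthiolan-1-ium-1-yl]-1-(3,4,5-trimethoxyphenyl)propan-2-yl]-5-(triisopropylsilyloxy)phenolate (betaine) | C=CCc1cc([C@H](C)[C@H](c2cc(OC)c(OC)c(OC)c2)[S+]2[C@@H](C)CC[C@@H]2C)c([O-])cc1O[Si](C(C)C)(C(C)C)C(C)C | intermediate
14 | (2S,3S)-5-allyl-3-methyl-6-(triisopropylsilyloxy)-2-(3,4,5-trimethoxyphenyl)-2,3-dihydrobenzofuran | C=CCc1cc2c(cc1O[Si](C(C)C)(C(C)C)C(C)C)O[C@H](c1cc(OC)c(OC)c(OC)c1)[C@H]2C | intermediate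
15 | (2S,3S)-5-allyl-3-methyl-2-(3,4,5-trimethoxyphenyl)-2,3-dihydrobenzofuran-6-ol | C=CCc1cc2c(cc1O)O[C@H](c1cc(OC)c(OC)c(OC)c1)[C@H]2C | target

**Step count and risks**
Total: 9 steps. Longest linear sequence: 6 steps (1, 2, 3, 4, 8, 9).

Step 8. The benzylide may add with poor facial discrimination, may hand its benzyl group to the phenoxide of 5 instead of adding through carbon, or may be outrun by tautomerisation of the quinone methide to a vinylphenol. The fallback uses known chemistry and sets out from sulfone 5. The established annulation of the same quinone methide with an ester-stabilised ylide, ethyl (dimethyl-λ4-sulfanylidene)acetate (Cs2CO3, CH2Cl2, rt), should give racemic trans ethyl 5-allyl-3-methyl-6-(triisopropylsilyloxy)-2,3-dihydrobenzofuran-2-carboxylate F1. Me3SnOH (1,2-dichloroethane, 80 °C) should hydrolyse it, sparing the silyl ether, to racemic trans 5-allyl-3-methyl-6-(triisopropylsilyloxy)-2,3-dihydrobenzofuran-2-carboxylic acid F2. Classical resolution (crystallisation of a 1-phenylethylammonium salt, or chromatography on a chiral phase) would give (2S,3S)-5-allyl-3-methyl-6-(triisopropylsilyloxy)-2,3-dihydrobenzofuran-2-carboxylic acid F3. N-Hydroxyphthalimide and DIC would convert it into the 1,3-dioxoisoindolin-2-yl ester F4. Nickel-catalysed decarboxylative arylation (NiCl2·glyme, 4,4′-di-tert-butyl-2,2′-bipyridine, THF/DMF, rt) with (3,4,5-trimethoxyphenyl)zinc chloride F5, made from 5-bromo-1,2,3-trimethoxybenzene with Mg/LiCl and then ZnCl2, should then place the aryl group anti to the C3 methyl through the C2 radical. The route is rejoined at 14.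

Step 1. Oxidative addition into the electron-rich, unprotected bromoresorcinol may be sluggish, and palladium hydride may move the allyl double bond into conjugation at the temperature required. The fallback sets out from 1. Acetylation of both phenols (Ac2O, pyridine) gives 4-acetyl-6-bromo-1,3-phenylene diacetate F6, whose electron-poorer C–Br bond should couple with allylSnBu3 at lower temperature (Pd2(dba)3, tri(2-furyl)phosphine, toluene, 70 °C) to give 4-acetyl-6-allyl-1,3-phenylene diacetate F7. Methanolysis (K2CO3, MeOH, 0 °C) rejoins the route at 2.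

Step 7. S-Alkylation of the hindered thiolane may be slow and reversible (bromide return), leaving halide and sulfide unconsumed. The fallback sets out from thiolane 8 and uses commercial 3,4,5-trimethoxybenzyl alcohol with HBF4·OEt2 (Et2O/CH2Cl2, 0 °C → rt). The acid ionises the alcohol, the sulfide captures the benzylic cation, and no nucleophilic counter-ion is present to reverse the alkylation. The route is rejoined at salt 10; this fallback makes no compound outside the list (F0).

**Further compounds**
F1 | step 8 | racemic trans ethyl 5-allyl-3-methyl-6-(triisopropylsilyloxy)-2,3-dihydrobenzofuran-2-carboxylate (both enantiomers) | C=CCc1cc2c(cc1O[Si](C(C)C)(C(C)C)C(C)C)O[C@H](C(=O)OCC)[C@H]2C.C=CCc1cc2c(cc1O[Si](C(C)C)(C(C)C)C(C)C)O[C@@H](C(=O)OCC)[C@@H]2C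
F2 | step 8 | racemic trans 5-allyl-3-methyl-6-(triisopropylsilyloxy)-2,3-dihydrobenzofuran-2-carboxylic acid (both enantiomers) | C=CCc1cc2c(cc1O[Si](C(C)C)(C(C)C)C(C)C)O[C@H](C(=O)O)[C@H]2C.C=CCc1cc2c(cc1O[Si](C(C)C)(C(C)C)C(C)C)O[C@@H](C(=O)O)[C@@H]2C
F3 | step 8 | (2S,3S)-5-allyl-3-methyl-6-(triisopropylsilyloxy)-2,3-dihydrobenzofuran-2-carboxylic acid | C=CCc1cc2c(cc1O[Si](C(C)C)(C(C)C)C(C)C)O[C@H](C(=O)O)[C@H]2C
F4 | step 8 | 1,3-dioxoisoindolin-2-yl (2S,3S)-5-allyl-3-methyl-6-(triisopropylsilyloxy)-2,3-dihydrobenzofuran-2-carboxylate | C=CCc1cc2c(cc1O[Si](C(C)C)(C(C)C)C(C)C)O[C@H](C(=O)ON1C(=O)c3ccccc3C1=O)[C@H]2C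
F5 | step 8 | (3,4,5-trimethoxyphenyl)zinc chloride | COc1cc([Zn]Cl)cc(OC)c1OC
F6 | step 1 | 4-acetyl-6-bromo-1,3-phenylene diacetate | CC(=O)Oc1cc(OC(C)=O)c(C(C)=O)cc1Br
F7 | step 1 | 4-acetyl-6-allyl-1,3-phenylene diacetate | CC(=O)Oc1cc(OC(C)=O)c(C(C)=O)cc1CC=C
F0 | step 7 | none | none
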